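If Thursday's flask is to tell me more than Monday's did, I need the chance that a target molecule is still there at 23 h. Thursday's charge is Monday's, 0.150 M of starting material.

| flask | starting material | target | time |
|---|---|---|---|
| Monday's | 0.150 M |  |  |
| Saturday's | 0.0600 M |  |  |
| Wednesday's | 0.150 M | 0.0750 M |  |
| Tuesday's | 0.300 M |  |  |
| Thursday's | 0.150 M |  | 23 h |

| run | time / h | [target] / M |
|---|---|---|
| Monday's run | 0.23 | 3 × 10⁻⁴ |
| Monday's run | 0.40 | 0.0017 |
| Monday's run | 0.68 | 0.0048 |
| Monday's run | 1.2 | 0.0125 |
| Monday's run | 2.0 | 0.0249 |
| Monday's run | 3.4 | 0.0449 |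
| Monday's run | 5.8 | 0.0568 |
| Saturday's run | 0.23 | 0 |
| Saturday's run | 0.40 | 5 × 10⁻⁴ |
| Saturday's run | 0.68 | 0.0020 |
| Saturday's run | 1.2 | 0.0018 |
| Saturday's run | 2.0 | 0.0052 |
| Saturday's run | 3.4 | 0.0094 |
| Saturday's run | 5.8 | 0.0139 |
| Wednesday's run | 0.23 | 0.0731 |
| Wednesday's run | 0.40 | 0.0727 |
| Wednesday's run | 0.68 | 0.0745 |
| Wednesday's run | 1.2 | 0.0782 |
| Wednesday's run | 2.0 | 0.0872 |
| Wednesday's run | 3.4 | 0.0962 |
| Wednesday's run | 5.8 | 0.0984 |
| Tuesday's run | 0.23 | 0.0015 |
| Tuesday's run | 0.40 | 0.0079 |
| Tuesday's run | 0.68 | 0.0188 |
| Tuesday's run | 1.2 | 0.0450 |
| Tuesday's run | 2.0 | 0.0817 |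
| Tuesday's run | 3.4 | 0.1244 |
| Tuesday's run | 5.8 | 0.1455 |

(standard deviation of a reading: 0.001 M)

- Overall: starting material -> target.
- Constant volume, constant temperature.
- An order is taken over about fifteen percent of the charge, up and down.

- reaction order in [starting material] at the outset, round the charge of the Monday's run, defined at two percent of the starting material turned into target (one fixed amount of target, the same in the runs compared)
- target in the Thursday's run at 23 h, as a share of the starting material charged
- which of these the readings show (the product binds the substrate / the substrate pairs with itself / nothing beyond the main steps / two substrates go astray together / the product decays)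

Wednesday's flask is Monday's recipe with 0.0750 M of target added at the start. If formation runs alike in both flasks, the gap in c(target) between them follows that added dose. The gap is 0.0728 M at 0.23 h and 0.0416 M at 5.8 h. Read as a first-order loss, this gives 0.100 h⁻¹. I call this the toll, the chance per hour that a target molecule is lost.

Now I follow one molecule. At each moment it either stays or goes, so a molecule present at 5.8 h lasts to 23 h with a chance of 17.8 %. Thursday's flask has Monday's charge, so if it holds Monday's 0.0568 M at 5.8 h, I estimate that this stock comes down to 0.0101 M at 23 h, which is 6.73 % of the charge. That figure counts the stock at 5.8 h and leaves out target made later.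

So I leave Thursday's charge unchanged and keep the reading at 23 h.

The forecast gives 18 % for Thursday's flask, an order of 1.15, and the answer that the product decays: “It does not depend on substrate, and the early dip in Wednesday's target fits this, so the product decays.” Its share is higher than my 6.73 %, since it adds target formed after 5.8 h.

    2 starting material ⇌ intermediate + starting material (1.753 M⁻¹ h⁻¹, 0.1555 M⁻¹ h⁻¹)
    intermediate → target (0.7992 h⁻¹)
    target → decomposed product (0.1048 h⁻¹)

Thursday's flask gives 17.1 % of its charge, or 0.0256 M of target, with an order of 1.2 and the answer that the product decays. A fit with the substrate pairing with itself leaves a root mean square residual of 7.8 in units of the scatter. At the toll of 0.100 h⁻¹, the survivors of a stock equal to Monday's at 5.8 h come to 39.5 % of Thursday's target, and this estimate puts the target formed after that time and still present at 0.0155 M.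

The readings come from a simulation for substances that don't exist; the scatter is artificial.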